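**Plan**

Numbering: cyclopentane C1(CH3)–C2–C3–C4(OH, iPr)–C5(H); cycloheptane C5–C6(OCOAr)–C7–C8(CH3, OH)–C9(OH)–C10–C1. β is the face of the C1 methyl, and every precursor atom carries the number of the target atom it becomes.
Retrosynthetic cuts, in order: phenol O–benzyl; C8–O and C9–O (osmylation of C8=C9); the C6 O–acyl bond; C4–isopropyl; C8–CH3; last, the ring-fusion bond C1–C5.
Enabling feature: the fusion bond joins quaternary C1 to C5, and C5 is flanked by oxygenated C6. With C6 as a ketone, the array C1–C5–C6(=O) is what remains after C1 has moved from C6 to C5, so the 5–7 bicycle unfolds to a 6–6 cis-decalin with C6–OH and a C5 leaving group. That decalin is the diol of an angular-methyl octalone whose carbonyl is C4.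
Forward order: both rings are bought as a decalin. Steps 1–4 dress C4–C6, and step 5 turns 6–6 into 5–7 in one event. The new C6 ketone then brings in C8–CH3 and C8=C9, C4 is oxidised and isopropylated, and ester and diol come last.
Stereochemistry: C1 is purchased. C5 comes from inversion at a β-mesylate that was set by OH-directed osmylation. C4 comes from α-face organocerium attack, C6 from hydride delivered by the 4β-OH, and C8/C9 from osmylation of the convex α face.

Key step: step 5

Assumption: (S)-(+)-4a-methyl-4,4a,5,6,7,8-hexahydronaphthalen-2(3H)-one is taken as a catalogue compound (otherwise two operations from 2-methylcyclohexanone, (R)-1-phenylethylamine and methyl vinyl ketone); C10 needs no oxygen because the ketone born in step 5 is the only handle ring B requires.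

Step 1
Reactants: 1 (S)-4a-methyl-4,4a,5,6,7,8-hexahydronaphthalen-2(3H)-one
Product: 2 (2S,4aS)-4a-methyl-2,3,4,4a,5,6,7,8-octahydronaphthalen-2-ol (4β-OH, C5=C6)
Conditions: NaBH4, CeCl3·7H2O, MeOH, −78 to 0 °C
Reagents that add atoms: none
Why: Luche reduction: the cerium-modified borohydride adds only 1,2 to the enone, and axial delivery from the α face, away from the angular methyl as in Δ4-3-keto steroids, should set the pseudo-equatorial 4β-carbinol that steers step 2.

Step 2
Reactants: 2 4β-allylic alcohol
Product: 4 1β-methyl-cis-decalin-4β,5β,6β-triol, via TMEDA-chelated 5β,6β-osmate ester 3 (not isolated)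
Conditions: OsO4 (1.05 equiv), TMEDA, CH2Cl2, −78 °C; then aq Na2SO3, THF, reflux
Reagents that add atoms: osmium tetroxide, O=[Os](=O)(=O)=O
Why: Hydrogen-bond-directed dihydroxylation: the electron-rich OsO4–TMEDA chelate accepts a hydrogen bond from the 4β-OH and should therefore add suprafacially ([3+2]) to the β face of C5=C6, overriding the steric bias of the C1 methyl and setting C5–O and C6–O both β (cis-decalin).

Step 3
Reactants: 4 4β,5β,6β-triol
Product: 6 4β-(4-methoxybenzyloxy)-1β-methyl-cis-decalin-5β,6β-diol, via 4,5-O-dibutylstannylene acetal 5 (not isolated)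
Conditions: Bu2SnO, toluene, reflux (−H2O); then PMBCl, Bu4NI (cat.), 80 °C
Reagents that add atoms: 4-methoxybenzyl chloride, COc1ccc(CCl)cc1
Why: Stannylene-mediated regioselective O-alkylation: tin bridges the cis-vicinal O4/O5 pair and the less hindered O4, remote from fully substituted C6, is alkylated, a benzyl-type ether being chosen because a silyl group on the 4β-oxygen could hop to the syn-axial C6 alkoxide in step 5.

Step 4
Reactants: 6 4β-PMB ether 5β,6β-diol
Product: 7 6β-hydroxy-4β-(4-methoxybenzyloxy)-1β-methyl-cis-decalin-5β-yl methanesulfonate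
Conditions: MsCl, Et3N, CH2Cl2, 0 °C
Reagents that add atoms: methanesulfonyl chloride, CS(=O)(=O)Cl
Why: Sulfonylation through sulfene reaches the hindered secondary C5–OH while the tertiary C6–OH stays free, so the leaving group ends up β and, in the preferred chair–chair form, equatorial.

Step 5
Reactants: 7 cis-decalin 6β-ol 5β-mesylate
Product: 9 trans-fused 4β-(4-methoxybenzyloxy)-1β-methyl-5αH-perhydroazulen-6-one, via potassium C6-alkoxide 8 (not isolated)
Conditions: KOtBu (1.05 equiv), THF–t-BuOH, 0 °C; pH 7 phosphate buffer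
Reagents that add atoms: none
Why: KOtBu turns the tertiary C6–OH into alkoxide 8, and electron release from O6 is coupled with departure of the equatorial 5β-mesylate, so the ring-fusion bond C6–C1, antiperiplanar to C5–O, slides from C6 to C5 in one concerted suprafacial 1,2-alkyl shift in which no carbocation is released. The closest known reaction type is the base-induced semipinacol (pinacol-type) rearrangement of cis-decalin vicinal diol monosulfonates to hydroazulenones. The single new bond C1–C5 closes the cyclopentane C1–C2–C3–C4–C5 by contraction of ring A and at the same time closes the cycloheptanone C1–C5–C6–C7–C8–C9–C10 by insertion of C5 into ring B, so neither ring arises by end-to-end cyclisation. The new stereocentre C5 is fixed by inversion at the mesylate carbon with retention at C1, so a β leaving group leaves H5 on the α face, trans to the C1 methyl. The step needs migration of C1 rather than of C7, C3 or hydride: in the chair–chair form that avoids a syn-diaxial methyl/mesylate contact the mesylate is equatorial, so only the ring bonds C6–C1 and C4–C3 are aligned, only C6 carries the pushing alkoxide, fully substituted C1 is the better migrating carbon, the cis O6/OMs geometry excludes epoxide closure and the PMB ether cannot wander to O6. The base is used up as KOMs, which together with low temperature and the buffered quench should keep C5 from epimerising and the β-alkoxy group from E1cB loss.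

Step 6
Reactants: 9 perhydroazulen-6-one
Product: 11 trans-fused 4β-(4-methoxybenzyloxy)-1β-methyl-5αH-hydroazulen-7-en-6-one, via lithium C6(O)=C7 enolate 10 (not isolated)
Conditions: LDA, THF, −78 °C; then N-tert-butylbenzenesulfinimidoyl chloride, −78 °C
Reagents that add atoms: none
Why: Mukaiyama dehydrogenation: LDA takes the accessible C7 proton under kinetic control and leaves the tertiary C5–H alone, so C5 and the β-alkoxy group are safe, and S-attack of the enolate on the sulfinimidoyl chloride followed by intramolecular syn elimination at low temperature gives the C7=C8 enone.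

Step 7
Reactants: 11 7-en-6-one
Product: 13 trans-fused 4β-(4-methoxybenzyloxy)-1β,8-dimethyl-5αH-hydroazulen-7-en-6-one, via lithium 8-methyl enolate 12 (not isolated)
Conditions: MeLi (2 equiv), CuI, Et2O, −78 to −40 °C; then N-tert-butylbenzenesulfinimidoyl chloride, THF, −78 °C
Reagents that add atoms: methyllithium (used as Me2CuLi), [Li]C
Why: Gilman cuprate 1,4-addition places the methyl group on C8 and the regiodefined enolate is dehydrogenated in the same flask by the sulfinimidoyl chloride (known one-pot β-alkylation of enones), which erases the transient C8 stereocentre.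

Step 8
Reactants: 13 8-methyl-7-en-6-one
Product: 14 6-(trimethylsilyloxy)-6,8-diene (C6=C7–C8(CH3)=C9) of the same skeleton
Conditions: TMSOTf, Et3N, CH2Cl2, 0 °C; pentane, filtration
Reagents that add atoms: trimethylsilyl triflate, C[Si](C)(C)OS(=O)(=O)C(F)(F)F
Why: Soft enolisation (silyl triflate plus amine) of a β-alkyl enone gives the linear dienol ether, as with Δ4-3-keto steroids, because the α′ proton on C5 is tertiary and wedged between C1 and C4, and loss of a ring proton from C9 gives the more substituted endocyclic diene.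

Step 9
Reactants: 14 silyl dienol ether
Product: 17 trans-fused 4β-(4-methoxybenzyloxy)-1β,8-dimethyl-5αH-hydroazulen-8-en-6β-ol, via lithium dienolate 15 (not isolated), via β,γ-enone 16 (not isolated)
Conditions: MeLi, THF, −20 °C; cannulated into AcOH–THF, −78 °C; then CeCl3·7H2O, MeOH, NaBH4, −78 to −40 °C
Reagents that add atoms: none
Why: Reductive deconjugation: methyllithium releases the regiodefined lithium dienolate from silicon, kinetic protonation of a dienolate occurs at the α-carbon C7 and leaves C8=C9, and Luche reduction at low temperature traps the β,γ-enone before it can reconjugate, hydride entering from the open α face to give the 6β-alcohol, whose configuration is corrected in steps 15 and 16.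

Step 10
Reactants: 17 8-en-6β-ol
Product: 18 6β-(tert-butyldimethylsilyloxy) ether of 17
Conditions: TBSOTf, 2,6-lutidine, CH2Cl2, 0 °C to rt
Reagents that add atoms: tert-butyldimethylsilyl triflate, CC(C)(C)[Si](C)(C)OS(=O)(=O)C(F)(F)F
Why: Silyl triflate and lutidine silylate even the hindered axial 6β-OH, and the resulting bulky β-substituent helps to screen the β face of C4 in step 13.

Step 11
Reactants: 18 4β-PMB ether 6β-silyl ether
Product: 19 6β-(tert-butyldimethylsilyloxy)-1β,8-dimethyl-5αH-hydroazulen-8-en-4β-ol
Conditions: DDQ, CH2Cl2–pH 7 buffer, 0 °C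
Reagents that add atoms: none
Why: Oxidative PMB cleavage: DDQ abstracts benzylic hydride from the electron-rich ether and water collapses the oxocarbenium ion, leaving the silyl ether and the trisubstituted alkene untouched.

Step 12
Reactants: 19 4β-ol
Product: 20 6β-(tert-butyldimethylsilyloxy)-1β,8-dimethyl-5αH-hydroazulen-8-en-4-one
Conditions: Dess–Martin periodinane, NaHCO3, CH2Cl2, 0 °C to rt
Reagents that add atoms: none
Why: Dess–Martin oxidation under buffered, non-basic conditions gives the cyclopentanone without epimerising C5 or expelling the β-silyloxy group.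

Step 13
Reactants: 20 hydroazulen-4-one; 21 isopropylmagnesium chloride
Product: 22 6β-(tert-butyldimethylsilyloxy)dauc-8-en-4β-ol (4α-isopropyl, 4β-OH)
Conditions: anhydrous CeCl3, 21, THF, −78 °C; then 20, −78 °C; H2O
Reagents that add atoms: isopropylmagnesium chloride (21), CC(C)[Mg]Cl
Why: Organocerium 1,2-addition: the weakly basic, oxophilic reagent suppresses enolisation, β-hydride reduction and E1cB loss, and it should attack the C4 carbonyl from the α face, opposite the C1 methyl and the 6β-silyloxy group, setting isopropyl α and hydroxyl β.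

Step 14
Reactants: 22 silyl ether
Product: 23 dauc-8-ene-4β,6β-diol
Conditions: Bu4NF, THF, rt to 45 °C
Reagents that add atoms: none
Why: Fluoride-driven desilylation (strong Si–F bond) frees the C6 carbinol, and no other group is sensitive to fluoride or mild base at this stage.

Step 15
Reactants: 23 4β,6β-diol
Product: 24 4β-hydroxydauc-8-en-6-one
Conditions: Dess–Martin periodinane, NaHCO3, CH2Cl2, 0 °C
Reagents that add atoms: none
Why: Dess–Martin oxidation touches only the secondary C6 carbinol, the tertiary C4–OH being inert, and the bicarbonate buffer should prevent reconjugation of C8=C9 and retro-aldol opening.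

Step 16
Reactants: 24 β-hydroxy ketone
Product: 26 dauc-8-ene-4β,6α-diol, via C4-alkoxydiacetoxyborohydride 25 (not isolated)
Conditions: Me4NBH(OAc)3, MeCN–AcOH, −30 to 0 °C
Reagents that add atoms: none
Why: Evans–Saksena reduction: the 4β-OH exchanges with one acetate on boron and the bound hydride is delivered through a six-membered transition state to the β face of C6, giving the anti-1,3-diol, that is the equatorial 6α-carbinol.

Step 17
Reactants: 26 4β,6α-diol; 27 4-(benzyloxy)benzoic acid
Product: 29 6α-[4-(benzyloxy)benzoyloxy]dauc-8-en-4β-ol, via O-acylisourea 28 (not isolated)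
Conditions: DCC, DMAP (cat.), CH2Cl2, 0 °C to rt
Reagents that add atoms: 4-(benzyloxy)benzoic acid (27), O=C(O)c1ccc(OCc2ccccc2)cc1
Why: Steglich esterification acylates the only secondary alcohol, the equatorial 6α-OH, while the tertiary 4β-OH does not react, and the benzyl ether keeps the phenol from self-acylation.

Step 18
Reactants: 29 benzyl-protected ester alkene
Product: 30 6α-[4-(benzyloxy)benzoyloxy]daucane-4β,8α,9α-triol
Conditions: OsO4 (2 mol %), NMO, acetone–H2O, rt
Reagents that add atoms: N-methylmorpholine N-oxide, C[N+]1([O-])CCOCC1; water, O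
Why: Upjohn dihydroxylation: suprafacial [3+2] addition to the only alkene from the convex α face of the chair-like cycloheptene, whose β face lies under the axial C1 methyl, should set 8α-OH and 9α-OH in one event.

Step 19
Reactants: 30 benzyl ether triol
Product: 31 6α-(4-hydroxybenzoyloxy)daucane-4β,8α,9α-triol (CNP0197754.3)
Conditions: H2 (1 atm), Pd/C, EtOAc–EtOH, rt
Reagents that add atoms: none
Why: Hydrogenolysis of the benzyl aryl ether over palladium is neutral and, with no alkene left, leaves the ester and the three carbinols unchanged.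

**Compound list**

1 | (S)-4a-methyl-4,4a,5,6,7,8-hexahydronaphthalen-2(3H)-one | C[C@]12CCC(=O)C=C1CCCC2 | starting material
2 | (2S,4aS)-4a-methyl-2,3,4,4a,5,6,7,8-octahydronaphthalen-2-ol (4β-OH) | C[C@]12CC[C@H](O)C=C1CCCC2 | intermediate
3 | cyclic 5β,6β-ester of hexavalent osmium from 2, chelated by TMEDA | C[C@]12CC[C@H](O)[C@@H]3O[Os](=O)(=O)O[C@]13CCCC2.CN(C)CCN(C)C | intermediate
4 | 1β-methyl-cis-decalin-4β,5β,6β-triol | C[C@]12CC[C@H](O)[C@H](O)[C@@]1(O)CCCC2 | intermediate
5 | 4,5-O-dibutylstannylene acetal of 4 | C[C@]12CC[C@@H]3O[Sn](CCCC)(CCCC)O[C@@H]3[C@@]1(O)CCCC2 | intermediate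
6 | 4β-(4-methoxybenzyloxy)-1β-methyl-cis-decalin-5β,6β-diol | C[C@]12CC[C@H](OCc3ccc(OC)cc3)[C@H](O)[C@@]1(O)CCCC2 | intermediate
7 | 6β-hydroxy-4β-(4-methoxybenzyloxy)-1β-methyl-cis-decalin-5β-yl methanesulfonate | C[C@]12CC[C@H](OCc3ccc(OC)cc3)[C@H](OS(C)(=O)=O)[C@@]1(O)CCCC2 | intermediate
8 | potassium C6-alkoxide of 7 | C[C@]12CC[C@H](OCc3ccc(OC)cc3)[C@H](OS(C)(=O)=O)[C@@]1([O-])CCCC2.[K+] | intermediate
9 | trans-fused 4β-(4-methoxybenzyloxy)-1β-methyl-5αH-perhydroazulen-6-one | COc1ccc(CO[C@H]2CC[C@]3(C)CCCCC(=O)[C@H]32)cc1 | intermediate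
10 | lithium C6(O)=C7 enolate of 9 | COc1ccc(CO[C@H]2CC[C@]3(C)CCCC=C([O-])[C@H]32)cc1.[Li+] | intermediate
11 | 7-en-6-one derived from 9 | COc1ccc(CO[C@H]2CC[C@]3(C)CCC=CC(=O)[C@H]32)cc1 | intermediate
12 | lithium enolate after methyl addition (C8 configuration of no consequence) | COc1ccc(CO[C@H]2CC[C@]3(C)CCC(C)C=C([O-])[C@H]32)cc1.[Li+] | intermediate
13 | 8-methyl-7-en-6-one | COc1ccc(CO[C@H]2CC[C@]3(C)CCC(C)=CC(=O)[C@H]32)cc1 | intermediate
14 | 6-(trimethylsilyloxy)-8-methyl-6,8-diene | COc1ccc(CO[C@H]2CC[C@]3(C)CC=C(C)C=C(O[Si](C)(C)C)[C@H]32)cc1 | intermediate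
15 | lithium dienolate from 14 | COc1ccc(CO[C@H]2CC[C@]3(C)CC=C(C)C=C([O-])[C@H]32)cc1.[Li+] | intermediate
16 | 8-methyl-8-en-6-one (β,γ-enone) | COc1ccc(CO[C@H]2CC[C@]3(C)CC=C(C)CC(=O)[C@H]32)cc1 | intermediate
17 | 4β-(4-methoxybenzyloxy)-1β,8-dimethyl-5αH-hydroazulen-8-en-6β-ol | COc1ccc(CO[C@H]2CC[C@]3(C)CC=C(C)C[C@@H](O)[C@H]32)cc1 | intermediate
18 | 6β-TBS ether of 17 | COc1ccc(CO[C@H]2CC[C@]3(C)CC=C(C)C[C@@H](O[Si](C)(C)C(C)(C)C)[C@H]32)cc1 | intermediate
19 | 6β-(tert-butyldimethylsilyloxy)-1β,8-dimethyl-5αH-hydroazulen-8-en-4β-ol | O[C@H]1CC[C@]2(C)CC=C(C)C[C@@H](O[Si](C)(C)C(C)(C)C)[C@H]21 | intermediate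
20 | 6β-(tert-butyldimethylsilyloxy)-1β,8-dimethyl-5αH-hydroazulen-8-en-4-one | O=C1CC[C@]2(C)CC=C(C)C[C@@H](O[Si](C)(C)C(C)(C)C)[C@H]21 | intermediate
21 | isopropylmagnesium chloride | CC(C)[Mg]Cl | starting material
22 | 6β-(tert-butyldimethylsilyloxy)dauc-8-en-4β-ol (4α-isopropyl) | CC(C)[C@]1(O)CC[C@]2(C)CC=C(C)C[C@@H](O[Si](C)(C)C(C)(C)C)[C@H]21 | intermediate
23 | dauc-8-ene-4β,6β-diol | CC(C)[C@]1(O)CC[C@]2(C)CC=C(C)C[C@@H](O)[C@H]21 | intermediate
24 | 4β-hydroxydauc-8-en-6-one | CC(C)[C@]1(O)CC[C@]2(C)CC=C(C)CC(=O)[C@H]21 | intermediate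
25 | tetramethylammonium C4-alkoxydiacetoxyborohydride of 24 | CC(C)[C@]1(O[BH-](OC(C)=O)OC(C)=O)CC[C@]2(C)CC=C(C)CC(=O)[C@H]21.C[N+](C)(C)C | intermediate
26 | dauc-8-ene-4β,6α-diol | CC(C)[C@]1(O)CC[C@]2(C)CC=C(C)C[C@H](O)[C@H]21 | intermediate
27 | 4-(benzyloxy)benzoic acid | O=C(O)c1ccc(OCc2ccccc2)cc1 | starting material
28 | O-acylisourea from 27 and DCC | O=C(OC(=NC1CCCCC1)NC1CCCCC1)c1ccc(OCc2ccccc2)cc1 | intermediate
29 | 6α-[4-(benzyloxy)benzoyloxy]dauc-8-en-4β-ol | CC(C)[C@]1(O)CC[C@]2(C)CC=C(C)C[C@H](OC(=O)c3ccc(OCc4ccccc4)cc3)[C@H]21 | intermediate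
30 | 6α-[4-(benzyloxy)benzoyloxy]daucane-4β,8α,9α-triol | CC(C)[C@]1(O)CC[C@]2(C)C[C@H](O)[C@](C)(O)C[C@H](OC(=O)c3ccc(OCc4ccccc4)cc3)[C@H]21 | intermediate
31 | 6α-(4-hydroxybenzoyloxy)daucane-4β,8α,9α-triol (CNP0197754.3) | CC(C)[C@]1(O)CC[C@]2(C)C[C@H](O)[C@](C)(O)C[C@H](OC(=O)c3ccc(O)cc3)[C@H]21 | target

Total step count: 19. Longest linear sequence: 19 steps (1 to 31).

**Steps most likely to fail**

Risk 1 (step 9, together with the regiochemistry fixed in step 8). Three things may go wrong:
- proton loss from the C8 methyl or from C5 instead of C9 during dienol ether formation;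
- protonation of the dienolate at the γ-carbon;
- reconjugation of the alkene before the hindered ketone is reduced.

The fallback replaces kinetic protonation by a thermodynamic double-bond shift. It sets out from 13. Ethylene glycol, HC(OEt)3 and catalytic p-TsOH at room temperature should give the β,γ-unsaturated 6,6-ethylenedioxy acetal F5. The alkene should move into the more substituted endocyclic C8=C9 position, as in the acetalisation of Δ4-3-keto steroids. Brief hydrolysis on oxalic acid-loaded silica gel then frees 16, and immediate Luche reduction brings the sequence back to the route at 17.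

Risk 2 (step 5). Base left after the shift may enolise the new ketone towards C5. That would erode the trans ring fusion or expel the β-alkoxy group. Reaction through the other chair–chair form would move C7 instead of C1. The fallback keeps the same C1 shift but changes from alkoxide push to Lewis-acid pull with reduction in the same flask. It sets out from 7. Et3Al and DIBAL-H in CH2Cl2 at −78 °C form the C6 aluminium alkoxide, aluminium abstracts the mesylate, and the nascent ketone is reduced at once. The product is 4β-(4-methoxybenzyloxy)-1β-methyl-5αH-perhydroazulen-6β-ol F4, which has no acidic C5–H. Dess–Martin oxidation under neutral conditions returns to the route at 9.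

Risk 3 (step 2). The bulky chelated reagent has to approach the face that carries the angular methyl, so a sluggish reaction or poor facial selectivity is possible. The fallback installs the C6 oxygen by a different reaction and osmylates a less hindered alkene. It sets out from 1.
- Alkaline H2O2 should add to the β face to give the 5β,6β-epoxy-4-ketone F1.
- Wharton transposition (N2H4·H2O, AcOH, MeOH) gives the tertiary allylic alcohol 6β-hydroxy-1β-methyl-cis-octal-4-ene F2.
- OsO4–TMEDA, now directed by the 6β-OH onto the disubstituted C4=C5 bond, gives the TMEDA-chelated 4β,5β-osmate ester F3.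
- Sulfite cleavage of F3 comes back to the route at 4.

**Further compounds**

F1 | step 2 | 5β,6β-epoxy-1β-methyldecalin-4-one | C[C@]12CCC(=O)[C@@H]3O[C@]13CCCC2
F2 | step 2 | 6β-hydroxy-1β-methyl-cis-octal-4-ene | C[C@]12CCC=C[C@@]1(O)CCCC2
F3 | step 2 | TMEDA-chelated 4β,5β-ester of hexavalent osmium from F2 | C[C@]12CC[C@@H]3O[Os](=O)(=O)O[C@@H]3[C@@]1(O)CCCC2.CN(C)CCN(C)C
F4 | step 5 | 4β-(4-methoxybenzyloxy)-1β-methyl-5αH-perhydroazulen-6β-ol | COc1ccc(CO[C@H]2CC[C@]3(C)CCCC[C@@H](O)[C@H]32)cc1
F5 | step 9 | 6,6-ethylenedioxy-4β-(4-methoxybenzyloxy)-1β,8-dimethyl-5αH-hydroazulen-8-ene | COc1ccc(CO[C@H]2CC[C@]3(C)CC=C(C)CC4(OCCO4)[C@H]32)cc1
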